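**Plan**
1. Retrosynthetic cuts: first the two O-benzyl bonds and the 8-O-methyl bond. Ring A is then cut at C8–C8a (electrocyclic bond) and at C5–C4a (carbonyl-addition bond), which frees C5–C8 with their four oxygens as dimethyl squarate.
2. Enabling feature: ring A is hexasubstituted, with para oxygens on C5 and C8 bracketing the adjacent C6/C7 methoxyls, the pattern of a squarate-derived hydroquinone. Its sixth edge, C4a–C8a, is the C5=C6 bond of a monocyclic 2-aryl-3-oxy-4-pyranone (ring C) whose C6 still carries hydrogen.
3. Ring C goes back to a 2-furyl carbinol. The C2–C1' bond comes from an aryl Grignard reagent and 3-bromofurfural, and the furan bromine marks the future C4 carbonyl carbon.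
4. Forward order: ring B is bought. Ring C arises by Achmatowicz ring expansion and hydrolytic aromatisation. Iodination, I/Mg exchange and addition join the squarate at C4a, and ring A closes last by thermal 4π opening and 6π closure.
5. End game: methylation of the non-chelated 8-hydroxyl, then hydrogenolysis of both benzyl ethers.
6. Stereochemistry: the target is flat and achiral. Every stereocentre met on the way is transient, formed racemic and erased by aromatisation.

Key step: step 7

Assumption: the target has no stereocentre and no stereoaxis, so "single enantiomer" is read as the constitution drawn, and all chiral intermediates are used as racemates.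

**Step 1**
Reactants: 1 1-(benzyloxy)-4-bromobenzene; 2 3-bromofuran-2-carbaldehyde
Product: 4 (±)-[4-(benzyloxy)phenyl](3-bromofuran-2-yl)methanol, via 4-(benzyloxy)phenylmagnesium bromide 3 (not isolated)
Conditions: Mg, THF, 40 °C; then 2, THF, −20 → 0 °C; aq. NH4Cl
Reagents that add atoms: none
Why: Grignard 1,2-addition to the aldehyde is much faster than any Br/Mg exchange at the furyl bromide at this temperature, and the new carbinol centre is formed racemic on purpose because it becomes sp2 in step 3.

**Step 2**
Reactants: 4 (±)-[4-(benzyloxy)phenyl](3-bromofuran-2-yl)methanol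
Product: 5 (±)-2-[4-(benzyloxy)phenyl]-4-bromo-6-hydroxy-2H-pyran-3(6H)-one (mixture of C6 epimers)
Conditions: NBS (1.05 equiv), NaHCO3 (2 equiv), THF–H2O 4:1, 0 °C
Reagents that add atoms: water, O
Why: Achmatowicz rearrangement, in which bromonium transfer to the free furan C5 (the most nucleophilic site), hydrolysis and closure of the carbinol oxygen onto the unmasked aldehyde should give the pyranone with the furan C3 bromine now on C4; the buffer suppresses ionisation of the doubly activated carbinol, and the new C6 hemiacetal centre forms as an inconsequential epimer mixture that is lost in step 3.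

**Step 3**
Reactants: 5 (±)-2-[4-(benzyloxy)phenyl]-4-bromo-6-hydroxy-2H-pyran-3(6H)-one
Product: 6 2-[4-(benzyloxy)phenyl]-3-hydroxy-4H-pyran-4-one
Conditions: 1 M aq. H2SO4–1,4-dioxane 1:1, 85 °C
Reagents that add atoms: water, O
Why: Acid-catalysed aromatising hydrolysis, the last stage of the halogenative furfuryl alcohol to γ-pyrone conversion used for maltol-type compounds, in which enolisation of the benzylic C2–H, loss of the anomeric hydroxyl and addition–elimination of water at the bromine-bearing C4 should give the 3-hydroxy-4-pyranone and remove both stereocentres; because the halogen came with the furan, no free halogen ever meets the electron-rich aryl ether.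

**Step 4**
Reactants: 6 2-[4-(benzyloxy)phenyl]-3-hydroxy-4H-pyran-4-one
Product: 7 3-(benzyloxy)-2-[4-(benzyloxy)phenyl]-4H-pyran-4-one
Conditions: BnBr (1.5 equiv), K2CO3, DMF, 50 °C
Reagents that add atoms: benzyl bromide, BrCc1ccccc1
Why: Williamson etherification of the acidic enolic 3-hydroxyl, as in the preparation of benzyl maltol, and the excess of benzyl bromide would also re-protect any 4'-phenol bared by the acid of step 3.

**Step 5**
Reactants: 7 3-(benzyloxy)-2-[4-(benzyloxy)phenyl]-4H-pyran-4-one
Product: 8 3-(benzyloxy)-2-[4-(benzyloxy)phenyl]-5-iodo-4H-pyran-4-one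
Conditions: NIS (1.1 equiv), TFA (0.3 equiv), MeCN, 40 °C, dark
Reagents that add atoms: N-iodosuccinimide, O=C1CCC(=O)N1I
Why: Electrophilic α-iodination of a vinylogous ester, since C5 is the only unsubstituted carbon that is β to the ring oxygen and α to the carbonyl (the site that corresponds to C3 in chromone and flavone iodination), whereas ring B is deactivated by conjugation with the pyranone and C6 is the electron-poor β-carbon.

**Step 6**
Reactants: 8 3-(benzyloxy)-2-[4-(benzyloxy)phenyl]-5-iodo-4H-pyran-4-one; 9 dimethyl squarate
Product: 11 (±)-4-{5-(benzyloxy)-6-[4-(benzyloxy)phenyl]-4-oxo-4H-pyran-3-yl}-4-hydroxy-2,3-dimethoxycyclobut-2-en-1-one, via C5-magnesiated pyranone 10 (not isolated)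
Conditions: i-PrMgCl·LiCl (1.1 equiv), THF, −40 °C, 30 min; cannulated into 9 (1.3 equiv), THF, −78 → −20 °C; aq. NH4Cl
Reagents that add atoms: none
Why: Iodine–magnesium exchange with the turbo-Grignard reagent followed by 1,2-addition of the organomagnesium to a squarate carbonyl; α-iodo-β-oxy enones exchange quickly at low temperature, and alkenylmagnesium species with a β-oxygen (5-magnesiated 1,3-dioxin-4-ones and uracils) hold at −40 °C where lithium analogues fragment, while the new carbinol centre forms racemic and is erased in step 7.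

**Step 7**
Reactants: 11 (±)-4-{5-(benzyloxy)-6-[4-(benzyloxy)phenyl]-4-oxo-4H-pyran-3-yl}-4-hydroxy-2,3-dimethoxycyclobut-2-en-1-one
Product: 14 3,4'-bis(benzyloxy)-5,8-dihydroxy-6,7-dimethoxyflavone, via vinylketene 12 (not isolated), via 8a-H cyclohexadienone 13 (not isolated)
Conditions: toluene (degassed, 0.02 M), 110 °C, Ar
Reagents that add atoms: none
Why: Heating should open the cyclobutenone by conrotatory 4π electrocyclic cleavage of its C1–C4 bond to the dimethoxy vinylketene 12. This is the Moore-type thermal ring expansion of squarate-derived 4-aryl-, 4-heteroaryl- and 4-alkenyl-4-hydroxycyclobutenones, with the weakly aromatic pyranone C5=C6 bond serving as the alkenyl arm. Ring A closes by disrotatory 6π electrocyclisation in which the ketene carbon bonds to the pyranone C6–H carbon (new C8–C8a bond) to give dienone 13, and enolisation of the ring-fusion hydrogen then aromatises it to the 5,8-hydroquinone 14. The only new stereocentre, C8a of 13, forms racemic and disappears at once on tautomerisation, so no control element is needed. The step needs outward rotation of the hydroxyl so that the pyranonyl group lies cis to the ketene, which the donor torquoselectivity of oxygen substituents secures, and it needs a single closure site, which holds because the other neighbour of the attachment carbon is the C4 carbonyl carbon and offers no six-membered closure. Exclusion of oxygen should keep the product at the hydroquinone level.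

**Step 8**
Reactants: 14 3,4'-bis(benzyloxy)-5,8-dihydroxy-6,7-dimethoxyflavone
Product: 15 3,4'-bis(benzyloxy)-5-hydroxy-6,7,8-trimethoxyflavone
Conditions: MeI (1.1 equiv), K2CO3 (1.1 equiv), acetone (degassed), Ar, rt → 40 °C
Reagents that add atoms: iodomethane, CI
Why: Chelation-controlled Williamson methylation, the classic partial methylation of 5-hydroxyflavones, in which the 5-hydroxyl is tied up in a six-membered hydrogen bond to the C4 carbonyl so that one equivalent of MeI and a weak base should alkylate only the free 8-phenol, while argon prevents base-promoted oxidation to the quinone.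

**Step 9**
Reactants: 15 3,4'-bis(benzyloxy)-5-hydroxy-6,7,8-trimethoxyflavone
Product: 16 3,5,4'-trihydroxy-6,7,8-trimethoxyflavone
Conditions: H2 (1 atm), 10% Pd/C, EtOAc–MeOH, rt
Reagents that add atoms: none
Why: Catalytic hydrogenolysis should cleave the aryl benzyl ether and the enol benzyl ether, while the tetrasubstituted conjugated C2=C3 bond, the carbonyl and the methoxyls are inert at one atmosphere, as is usual in flavonol end games.

**Compound list**
1 | 1-(benzyloxy)-4-bromobenzene | Brc1ccc(OCc2ccccc2)cc1 | starting material
2 | 3-bromofuran-2-carbaldehyde | O=Cc1occc1Br | starting material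
3 | 4-(benzyloxy)phenylmagnesium bromide | Br[Mg]c1ccc(OCc2ccccc2)cc1 | intermediate
4 | (±)-[4-(benzyloxy)phenyl](3-bromofuran-2-yl)methanol | OC(c1ccc(OCc2ccccc2)cc1)c1occc1Br | intermediate
5 | (±)-2-[4-(benzyloxy)phenyl]-4-bromo-6-hydroxy-2H-pyran-3(6H)-one, C6 epimer mixture | O=C1C(Br)=CC(O)OC1c1ccc(OCc2ccccc2)cc1 | intermediate
6 | 2-[4-(benzyloxy)phenyl]-3-hydroxy-4H-pyran-4-one | O=c1ccoc(-c2ccc(OCc3ccccc3)cc2)c1O | intermediate
7 | 3-(benzyloxy)-2-[4-(benzyloxy)phenyl]-4H-pyran-4-one | O=c1ccoc(-c2ccc(OCc3ccccc3)cc2)c1OCc1ccccc1 | intermediate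
8 | 3-(benzyloxy)-2-[4-(benzyloxy)phenyl]-5-iodo-4H-pyran-4-one | O=c1c(I)coc(-c2ccc(OCc3ccccc3)cc2)c1OCc1ccccc1 | intermediate
9 | dimethyl squarate (3,4-dimethoxycyclobut-3-ene-1,2-dione) | COC1=C(OC)C(=O)C1=O | starting material
10 | C5-magnesiated pyranone, {5-(benzyloxy)-6-[4-(benzyloxy)phenyl]-4-oxo-4H-pyran-3-yl}magnesium chloride | O=c1c([Mg]Cl)coc(-c2ccc(OCc3ccccc3)cc2)c1OCc1ccccc1 | intermediate
11 | (±)-4-{5-(benzyloxy)-6-[4-(benzyloxy)phenyl]-4-oxo-4H-pyran-3-yl}-4-hydroxy-2,3-dimethoxycyclobut-2-en-1-one | COC1=C(OC)C(O)(c2coc(-c3ccc(OCc4ccccc4)cc3)c(OCc3ccccc3)c2=O)C1=O | intermediate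
12 | vinylketene, 4-hydroxy-2,3-dimethoxy-4-(pyranon-3-yl)buta-1,3-dien-1-one with the hydroxyl outward and the pyranonyl group cis to the ketene | O=C=C(OC)/C(OC)=C(/O)c1coc(-c2ccc(OCc3ccccc3)cc2)c(OCc2ccccc2)c1=O | intermediate
13 | (±)-8a-H cyclohexadienone, 3-(benzyloxy)-2-[4-(benzyloxy)phenyl]-5-hydroxy-6,7-dimethoxy-8aH-chromene-4,8-dione | O=C1C(OC)=C(OC)C(O)=C2C1OC(c1ccc(OCc3ccccc3)cc1)=C(OCc1ccccc1)C2=O | intermediate
14 | 3,4'-bis(benzyloxy)-5,8-dihydroxy-6,7-dimethoxyflavone | O=c1c(OCc2ccccc2)c(-c2ccc(OCc3ccccc3)cc2)oc2c(O)c(OC)c(OC)c(O)c12 | intermediate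
15 | 3,4'-bis(benzyloxy)-5-hydroxy-6,7,8-trimethoxyflavone | COc1c(OC)c(O)c2c(=O)c(OCc3ccccc3)c(-c3ccc(OCc4ccccc4)cc3)oc2c1OC | intermediate
16 | 3,5,4'-trihydroxy-6,7,8-trimethoxyflavone (achiral) | COc1c(OC)c(O)c2c(=O)c(O)c(-c3ccc(O)cc3)oc2c1OC | target

Total step count: 9. Longest linear sequence: 9 steps (from 1 or 2 to 16; 9 enters as a purchased building block in step 6).

**Steps most likely to fail**

**Step 6 (exchange and addition to the squarate).**
- What may go wrong: in the C5-metalated pyranone the ring oxygen sits on the neighbouring alkene carbon, anti to the metal. β-Elimination that opens the pyranone to an alkynyl ketone enolate may therefore overtake a slow addition of this stabilised, hindered nucleophile. Conjugate attack of the exchange reagent at C6 is a second drain.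
- Fallback: the squarate is attached at the other end of the same double bond. Setting out from 7, deprotonation of the acidic C6–H with TMPMgCl·LiCl (THF, −40 °C) should give the C6-magnesiated pyranone F1, which has no β-leaving group.
- Addition of F1 to 9 should give (±)-4-{5-(benzyloxy)-6-[4-(benzyloxy)phenyl]-4-oxo-4H-pyran-2-yl}-4-hydroxy-2,3-dimethoxycyclobut-2-en-1-one F2.
- Heating F2 in degassed toluene should close ring A by bonding the ketene carbon to the nucleophilic pyranone C5 (flavone C5–C4a). Because the squarate unit is symmetric, the same hydroquinone results. The fallback returns to the route at 14 and makes step 5 unnecessary.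

**Step 7 (ring expansion).**
- What may go wrong: material may be lost by oxidation of the free, electron-rich hydroquinone to the 5,8-quinone at the reaction temperature. The ketene may also be captured by the free hydroxyl or by adventitious nucleophiles before the 6π closure.
- Fallback: the carbinol oxygen is carried through the rearrangement in protected form. Setting out from 11, TESOTf and 2,6-lutidine (CH2Cl2, −78 → 0 °C) should give the (±)-4-O-triethylsilyl ether of 11 F3.
- Thermolysis of F3 follows the known behaviour of 4-silyloxycyclobutenones, in which the silyloxy group also rotates outward. It should give 3,4'-bis(benzyloxy)-8-hydroxy-6,7-dimethoxy-5-(triethylsilyloxy)flavone F4, which cannot be oxidised to a quinone and carries a single free phenol.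
- MeI and K2CO3 should then give 3,4'-bis(benzyloxy)-6,7,8-trimethoxy-5-(triethylsilyloxy)flavone F5. TBAF buffered with AcOH removes the silyl group, so the fallback returns at 15 without relying on chelation control.

**Step 5 (C5 iodination).**
- What may go wrong: site selectivity may be poor (iodination ortho to the benzyloxy group of ring B), the push–pull alkene may react sluggishly, or acid may remove the 3-O-benzyl group.
- Fallback: electrophilic substitution is replaced by directed C–H metalation. Setting out from 7, TMP2Zn·2MgCl2·2LiCl (0.6 equiv, THF, −30 °C → rt) should steer the amide base to the adjacent C5–H through carbonyl-bound MgCl2, as in the C3-zincation of chromones. This should give bis{5-(benzyloxy)-6-[4-(benzyloxy)phenyl]-4-oxo-4H-pyran-3-yl}zinc F6.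
- Iodolysis of F6 with I2 returns to the route at 8.

**Further compounds**
F1 | step 6 | C6-magnesiated pyranone | O=c1cc([Mg]Cl)oc(-c2ccc(OCc3ccccc3)cc2)c1OCc1ccccc1
F2 | step 6 | (±)-4-{5-(benzyloxy)-6-[4-(benzyloxy)phenyl]-4-oxo-4H-pyran-2-yl}-4-hydroxy-2,3-dimethoxycyclobut-2-en-1-one | COC1=C(OC)C(O)(c2cc(=O)c(OCc3ccccc3)c(-c3ccc(OCc4ccccc4)cc3)o2)C1=O
F3 | step 7 | (±)-4-O-triethylsilyl ether of 11 | COC1=C(OC)C(O[Si](CC)(CC)CC)(c2coc(-c3ccc(OCc4ccccc4)cc3)c(OCc3ccccc3)c2=O)C1=O
F4 | step 7 | 3,4'-bis(benzyloxy)-8-hydroxy-6,7-dimethoxy-5-(triethylsilyloxy)flavone | O=c1c(OCc2ccccc2)c(-c2ccc(OCc3ccccc3)cc2)oc2c(O)c(OC)c(OC)c(O[Si](CC)(CC)CC)c12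
F5 | step 7 | 3,4'-bis(benzyloxy)-6,7,8-trimethoxy-5-(triethylsilyloxy)flavone | COc1c(OC)c(O[Si](CC)(CC)CC)c2c(=O)c(OCc3ccccc3)c(-c3ccc(OCc4ccccc4)cc3)oc2c1OC
F6 | step 5 | bis{5-(benzyloxy)-6-[4-(benzyloxy)phenyl]-4-oxo-4H-pyran-3-yl}zinc | O=c1c([Zn]c2coc(-c3ccc(OCc4ccccc4)cc3)c(OCc3ccccc3)c2=O)coc(-c2ccc(OCc3ccccc3)cc2)c1OCc1ccccc1
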